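## Structural features

The target joins a trans-fused decalin of the eudesmane type (ring A: C1–C5 and C10; ring B: C5–C10; C14 is the methyl on C10, C15 the methyl on C4, C11 the carbinol carbon on C7) through one benzylic methine, C9', to a hexasubstituted phloroglucinol ring bearing two formyl groups; C9' also carries an isobutyl chain. Six stereocentres are present: C9', C1 and quaternary C10 are contiguous, C5 and the tertiary carbinol C4 complete ring A, and C7 on ring B is remote. Relative to C14, the C7 side chain and the C4 hydroxyl are syn, whereas H5, C15 and the C1 branch are anti, so the bulky C1 branch is axial on ring A. Fragile elements are the two tertiary alcohols (acid-promoted dehydration), the triphenol–dialdehyde array (incompatible with organometallic reagents and strong Lewis acids) and, in carbonyl intermediates, the epimerisable positions C1 and C5. The real difficulty is the C1/C10 pair: a quaternary carbon next to a tertiary one whose substituent sits in the less stable axial position, so the relationship must be created in the bond-forming event and cannot be reached by equilibration. Ring A, with oxygen at C4 and a carbon branch at C1, is the retron of a [4+2] cycloaddition: a diene C3=C4(OR)–C5=C10 hung on a ring B that already holds C7 combines with an acryloyl unit C1=C2, forming C1–C10 and C2–C3 together, and the endo rule places the C1 carbonyl anti to C14.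

## Logic of the disconnections

23 ⇒ 21 (through 22). The three phenolic O–H bonds and the C11 O–H bond are traced to three O–CH3 bonds and one O–Si bond. The hydrogen-bonded triphenol–dialdehyde tolerates neither organolithium reagents nor Lewis acids, whereas its permethylated form does. The gain is that all earlier intermediates are neutral and non-chelating. The forward step must dealkylate under basic conditions and remove silicon with only dilute acid, because both tertiary alcohols forbid boron or aluminium halides.

21 ⇒ 19. The two aryl–CHO bonds are cut. Each free ring position of 19 lies between two methoxy groups and is the most acidic C–H bond, and aldehydes carried earlier would block the aryllithium and cation steps. The arene is simplified to a symmetric trialkoxybenzene unit. The forward step must formylate twice in the presence of the C4 alkoxide, with the first aldehyde masked in the flask.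

19 ⇒ 18 ⇒ 16 + 17. After the terminal alkene is reinstated (18), the C9'–CH2 bond is cut. C9' lies between a trialkoxyaryl ring that stabilises a benzylic cation and stereocentre C1, whose substituents (H, C2 methylene, quaternary C10) differ strongly in size. This removes the C9' stereocentre and the four-carbon chain. The π-nucleophile must add to the planar cation anti to C10 without harm to the tertiary hydroxyl or the silyl ether.

16 ⇒ 13 + 14 (through 15). The aryl–C9' bond is cut between an aldehyde carbon and an ortho-metalated arene. This separates the whole aromatic part from the terpenoid part. Addition must outrun enolisation at C1; the carbinol configuration is irrelevant because the next step erases it.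

13 ⇒ 12 ⇒ 11 ⇒ 10. The C9' oxidation level is adjusted, the C4–C15 bond is cut to the C4 ketone, and the C5–H bond with the carbonyl is traced to the C4=C5 enol ether. A C4 ketone lets methyl enter equatorially, away from 1,3-diaxial C14, and the enol ether lets C5 be set by protonation. Two stereocentres and one carbon are removed. The forward steps need kinetic protonation at C5 anti to C14 without later equilibration, a non-basic methyl donor and an oxidation that does not epimerise C1.

10 ⇒ 9 ⇒ 7 + 8. With the C1 carbinol carbon returned to the imide level, the C1–C10 and C2–C3 bonds are cut together. This removes ring A, quaternary C10 and the C1 centre in one operation and leaves a monocyclic diene and a three-carbon dienophile. The forward step must be regioselective (acyl carbon next to C10), endo-selective (acyl anti to C14) and must select the diene face anti to the C7 group against a weak opposing preference of the ring, which calls for a chiral catalyst on the dienophile.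

7 ⇒ 5 + 6 ⇒ 3 ⇒ 2 ⇒ 1. The C4–C5 bond between the two alkenes is cut to an enol triflate and an α-alkoxyvinyl metal; the triflate is traced through enolate 4 to enone 3, and the silyl ether and hydroxyl to the isopropenyl group of 1. This reaches a chiral-pool ketone that already holds C7 in the correct configuration together with ring B, its side chain and C14. The demands are regiospecific enolate formation on the methyl-bearing carbon and isolation of the acid-labile diene under basic conditions.

## Other disconnections considered

Alternative 1: The aryl–C9' and C9'–CH2 bonds are cut at once; the decalin is untouched. In the forward sense 2,4-diformylphloroglucinol A1 would condense with the eudesmane C1-carbaldehyde A2 (the desilylated form of 13) to the o-quinone methide A3, which 17 would trap to give the methallyl analogue A4; hydrogenation would finish.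
- In its favour: the arene needs no protecting groups, the formyl groups are present from the start and no demethylation is required. From the aldehyde stage it would need two or three operations where the chosen route needs five (steps 10–14), so it is the better plan on end-game step economy.
- Equal: the control element at C9' is the same 1,2-induction from C1 on a planar C9'.
- Against: it does not build the decalin, so A2 must still be made (most simply by steps 1–9); it replaces the end game, not the key step. Condensation of a hindered, α-branched axial aldehyde with a deactivated phenol should be slow, and its catalysts can epimerise C1. A3 has H1 in the position for a 1,5-hydrogen shift to an o-vinylphenol, which would erase C1, and it can also be intercepted by A1 or react with 17 in a [4+2] sense.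
- Mechanistically, a neutral conjugate addition to A3 stands against a cationic SN1 trapping in the chosen plan; the latter has no tautomerisation channel.

Alternative 2: The C5–C10 and C8–C9 bonds are cut. A trienone A6, to be assembled from (R)-linalool A5, would undergo intramolecular Diels–Alder reaction of its isopropenyl ketone with the diene C5=C6–C7=C8 to give the octalone A7.
- In its favour: both rings and quaternary C10 arise in one step, which is more ring construction per step than the chosen cycloaddition. The C4 carbinol comes intact from the chiral pool, so C4 is handled at least as well as by the Grignard step. Hydrogenation of C6=C7 anti to C14 should set C7 correctly.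
- Against: the only stereocontrol element is quaternary C4, whose methyl and silyloxy groups differ little in size, so facial control over C5/C10 is expected to be weak. Tether-activated decatrienones tend toward cis-fused adducts, and the α-methyl dienophile is sluggish.
- Decisive structural point: A7 carries only a ketone at C1 next to quaternary C10. Any later hydrogenation or protonation at C1 would deliver hydrogen anti to C14 and put the branch syn, the opposite of the target; the chosen plan sets this relationship in the cycloaddition itself.
- Step economy is comparable up to the bicycle and worse after it.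

Alternative 3: The C4–C5 bond is cut. A carbene-catalysed intramolecular Stetter reaction of the achiral dienone aldehyde A8 would add the acyl-anion equivalent at C4 to one of the two enantiotopic β-carbons and give the enedione A9.
- In its favour: C10 is created by catalyst control from an achiral precursor, with no chiral-pool dependence, access to either enantiomer and no matched/mismatched issue; on this point it is the better plan. Its three differentiated carbonyl groups sit exactly at C1, C4 and C7.
- Against: it forms one bond, one ring and one lasting stereocentre, against two bonds and two stereocentres in the chosen step. The tethered addition necessarily gives the cis-fused ketone first, and trans fusion would depend on an equilibration of uncertain position. Six-membered closure beside a fully substituted carbon is at the slow end of this reaction type.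
- Afterwards C7 needs a three-carbon carbinol unit with stereocontrol, C4 needs a chemoselective methyl addition among three carbonyls, and C1 poses the same contra-steric problem as in Alternative 2. The step count would clearly exceed that of the chosen plan.

Key step: step 5

Remark on the chemistry: in the square-planar chelate of 8 with divalent copper, the (S,S)-tert-butyl-bis(oxazoline) ligand would expose the Re face of the α-carbon and, with endo addition, lead to the (1S,10S) adduct with C14 anti to the C7 side chain; the (R,R)-ligand, 2,2'-(propane-2,2-diyl)bis[(4R)-4-tert-butyl-4,5-dihydro-1,3-oxazole], is therefore specified.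

Remark on the chemistry: 6, 8, 14, 17 and the ligand are taken as catalogue compounds.

## Route

Step 1
Reactants: 1 (S)-(+)-carvone
Product: 2 (5S)-5-(2-hydroxypropan-2-yl)-2-methylcyclohex-2-en-1-one
Conditions: 50% aq. H2SO4, 0 °C to rt
Reagents that add atoms: water, O
Why: Markovnikov hydration of the 1,1-disubstituted alkene through the tertiary cation; the electron-poor ring alkene is not protonated and the stereocentre (later C7) is not involved.

Step 2
Reactants: 2 (5S)-5-(2-hydroxypropan-2-yl)-2-methylcyclohex-2-en-1-one
Product: 3 (5S)-2-methyl-5-{2-[(triethylsilyl)oxy]propan-2-yl}cyclohex-2-en-1-one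
Conditions: TESOTf, 2,6-lutidine, CH2Cl2, −78 to 0 °C
Reagents that add atoms: triethylsilyl trifluoromethanesulfonate, CC[Si](CC)(CC)OS(=O)(=O)C(F)(F)F
Why: Silylation of a hindered tertiary alcohol requires the silyl triflate; the ether removes the acidic proton before the hydride, palladium and Lewis-acid steps.

Step 3
Reactants: 3 (5S)-2-methyl-5-{2-[(triethylsilyl)oxy]propan-2-yl}cyclohex-2-en-1-one
Product: 5 (5S)-2-methyl-5-{2-[(triethylsilyl)oxy]propan-2-yl}cyclohex-1-en-1-yl trifluoromethanesulfonate, via lithium enolate 4 (not isolated)
Conditions: LiBH(s-Bu)3, THF, −78 °C; then PhNTf2, −78 °C to rt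
Reagents that add atoms: N-phenylbis(trifluoromethanesulfonimide), O=S(=O)(N(c1ccccc1)S(=O)(=O)C(F)(F)F)C(F)(F)F
Why: Conjugate hydride addition to the β-unsubstituted enone gives the enolate regiospecifically on the methyl-bearing carbon, and O-sulfonylation traps it as the tetrasubstituted enol triflate before it can equilibrate; no stereocentre is formed.

Step 4
Reactants: 5 (5S)-2-methyl-5-{2-[(triethylsilyl)oxy]propan-2-yl}cyclohex-1-en-1-yl trifluoromethanesulfonate; 6 tributyl(1-ethoxyvinyl)stannane
Product: 7 triethyl({2-[(1S)-3-(1-ethoxyethenyl)-4-methylcyclohex-3-en-1-yl]propan-2-yl}oxy)silane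
Conditions: Pd(PPh3)4 (5 mol%), LiCl, THF, 65 °C; filtration through Et3N-treated silica
Reagents that add atoms: none
Why: Stille coupling of an enol triflate with an α-alkoxyvinylstannane at zerovalent palladium, with chloride assisting transmetalation; the acid-labile 2-ethoxydiene is isolated under basic conditions.

Step 5
Reactants: 7 triethyl({2-[(1S)-3-(1-ethoxyethenyl)-4-methylcyclohex-3-en-1-yl]propan-2-yl}oxy)silane; 8 3-acryloyl-1,3-oxazolidin-2-one
Product: 9 3-{[(1R,6S,8aR)-4-ethoxy-8a-methyl-6-{2-[(triethylsilyl)oxy]propan-2-yl}-1,2,3,5,6,7,8,8a-octahydronaphthalen-1-yl]carbonyl}-1,3-oxazolidin-2-one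
Conditions: [Cu((R,R)-t-Bu-box)](SbF6)2 (10 mol%, from CuCl2, AgSbF6 and the ligand), 3 Å molecular sieves, CH2Cl2, −40 to 0 °C
Reagents that add atoms: none
Why: Normal-electron-demand Diels–Alder reaction in which 8, chelated through both carbonyl groups to square-planar divalent copper in its s-cis form, reacts with the s-cis diene C3=C4(OEt)–C5=C10 in a concerted, asynchronous [4+2] step (C2–C3 bonding ahead of C1–C10); the closest known type is the copper bis(oxazoline)-catalysed cycloaddition of acryloyl oxazolidinones with donor-substituted dienes. Ring A is closed by intermolecular [4+2] annulation onto ring B, both σ-bonds forming suprafacially on each component. Regiochemistry follows from the diene polarisation: the ethoxy group makes C3 the nucleophilic terminus, which bonds to the β-carbon C2, so the acyl carbon lands on C1 next to C10. C1 is controlled by the ligand: the tert-butyl group of the (R,R)-ligand covers the Re face of the α-carbon, the diene adds to the Si face and C1 becomes (R). C10 is controlled by the endo transition state: the chelated acyl group lies under the diene and ends cis to the outside substituent C9, hence anti to the inside methyl C14. With dienophile face and endo topology fixed, the diene reacts on the face anti to the C7 substituent, which puts C14 syn to it; the ring-B half-chair by itself is expected to prefer slightly the other face (axial attack syn to the equatorial C7 group), so catalyst control must outweigh this weak remote bias. Hydrolysis or cationic oligomerisation of the enol ether is suppressed by molecular sieves, the non-coordinating counter-ion and low temperature, and the C4=C5 enol ether is kept for the following steps.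

Step 6
Reactants: 9 3-{[(1R,6S,8aR)-4-ethoxy-8a-methyl-6-{2-[(triethylsilyl)oxy]propan-2-yl}-1,2,3,5,6,7,8,8a-octahydronaphthalen-1-yl]carbonyl}-1,3-oxazolidin-2-one
Product: 10 [(1R,6S,8aR)-4-ethoxy-8a-methyl-6-{2-[(triethylsilyl)oxy]propan-2-yl}-1,2,3,5,6,7,8,8a-octahydronaphthalen-1-yl]methanol
Conditions: LiBH4, MeOH (1 equiv), THF, 0 °C
Reagents that add atoms: none
Why: Borohydride reduction of the activated exocyclic imide carbonyl gives the primary alcohol and releases the oxazolidinone; C1 is not enolised and the enol ether is inert to hydride.

Step 7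
Reactants: 10 [(1R,6S,8aR)-4-ethoxy-8a-methyl-6-{2-[(triethylsilyl)oxy]propan-2-yl}-1,2,3,5,6,7,8,8a-octahydronaphthalen-1-yl]methanol
Product: 11 (4R,4aR,7S,8aS)-4-(hydroxymethyl)-4a-methyl-7-{2-[(triethylsilyl)oxy]propan-2-yl}octahydronaphthalen-1(2H)-one (trans-fused)
Conditions: 0.1 M HCl, THF–H2O, 0 °C, short contact; NaHCO3 quench
Reagents that add atoms: water, O
Why: Enol ether hydrolysis in which the rate-limiting protonation at C5 should occur along the axial trajectory of ring B on the face anti to axial C14, giving H5 anti to C14 (trans fusion); the reaction is stopped before acid-catalysed enolisation can equilibrate C5.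

Step 8
Reactants: 11 (4R,4aR,7S,8aS)-4-(hydroxymethyl)-4a-methyl-7-{2-[(triethylsilyl)oxy]propan-2-yl}octahydronaphthalen-1(2H)-one
Product: 12 (1R,4R,4aR,7S,8aS)-4-(hydroxymethyl)-1,4a-dimethyl-7-{2-[(triethylsilyl)oxy]propan-2-yl}decahydronaphthalen-1-ol
Conditions: CeCl3, MeMgBr (3.5 equiv), THF, −78 °C
Reagents that add atoms: methylmagnesium bromide, C[Mg]Br
Why: Organocerium variant of the Grignard 1,2-addition, weakly basic so that C5 is not enolised; axial approach is blocked by the 1,3-diaxial methyl C14, so methyl enters equatorially and the C4 hydroxyl ends axial, syn to C14.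

Step 9
Reactants: 12 (1R,4R,4aR,7S,8aS)-4-(hydroxymethyl)-1,4a-dimethyl-7-{2-[(triethylsilyl)oxy]propan-2-yl}decahydronaphthalen-1-ol
Product: 13 (1R,4R,4aS,6S,8aS)-4-hydroxy-4,8a-dimethyl-6-{2-[(triethylsilyl)oxy]propan-2-yl}decahydronaphthalene-1-carbaldehyde
Conditions: Dess–Martin periodinane, NaHCO3, CH2Cl2, 0 °C to rt
Reagents that add atoms: none
Why: Dess–Martin oxidation converts only the primary alcohol; buffered, non-basic conditions avoid epimerisation of the axial aldehyde at C1, and 13 is used at once.

Step 10
Reactants: 13 (1R,4R,4aS,6S,8aS)-4-hydroxy-4,8a-dimethyl-6-{2-[(triethylsilyl)oxy]propan-2-yl}decahydronaphthalene-1-carbaldehyde; 14 1,3,5-trimethoxybenzene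
Product: 16 (1R,4R,4aR,7S,8aS)-4-[hydroxy(2,4,6-trimethoxyphenyl)methyl]-1,4a-dimethyl-7-{2-[(triethylsilyl)oxy]propan-2-yl}decahydronaphthalen-1-ol as a mixture of C9' epimers, via 2,4,6-trimethoxyphenyllithium 15 (not isolated)
Conditions: 14, n-BuLi, THF, 0 °C to rt; then 13, −78 to −20 °C; aq. NH4Cl
Reagents that add atoms: none
Why: Directed ortho-lithiation between two methoxy groups gives 15, which should add to the aldehyde faster than it enolises C1 (one equivalent is spent on the C4 hydroxyl); both C9' epimers are acceptable because this centre is ionised in the next step.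

Step 11
Reactants: 16 (1R,4R,4aR,7S,8aS)-4-[hydroxy(2,4,6-trimethoxyphenyl)methyl]-1,4a-dimethyl-7-{2-[(triethylsilyl)oxy]propan-2-yl}decahydronaphthalen-1-ol; 17 trimethyl(2-methylallyl)silane
Product: 18 (1R,4S,4aR,7S,8aS)-1,4a-dimethyl-4-[(1S)-3-methyl-1-(2,4,6-trimethoxyphenyl)but-3-en-1-yl]-7-{2-[(triethylsilyl)oxy]propan-2-yl}decahydronaphthalen-1-ol
Conditions: Bi(OTf)3 (10 mol%), CH2Cl2, −40 to 0 °C
Reagents that add atoms: none
Why: Hosomi–Sakurai-type SN1 substitution in which the trialkoxybenzylic alcohol ionises under mild Lewis acid and the allylsilane adds to the planar cation. C9' is set by 1,2-induction: allylic 1,3-strain holds H1 in the cation plane beside the ortho-methoxy group, and the nucleophile should attack anti to quaternary C10 (over C2), giving (9'S). The C4 hydroxyl lies on the opposite face of ring A and cannot trap the cation.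

Step 12
Reactants: 18 (1R,4S,4aR,7S,8aS)-1,4a-dimethyl-4-[(1S)-3-methyl-1-(2,4,6-trimethoxyphenyl)but-3-en-1-yl]-7-{2-[(triethylsilyl)oxy]propan-2-yl}decahydronaphthalen-1-ol
Product: 19 (1R,4S,4aR,7S,8aS)-1,4a-dimethyl-4-[(1S)-3-methyl-1-(2,4,6-trimethoxyphenyl)butyl]-7-{2-[(triethylsilyl)oxy]propan-2-yl}decahydronaphthalen-1-ol
Conditions: H2 (1 atm), Pd/C, EtOAc, rt
Reagents that add atoms: none
Why: Heterogeneous hydrogenation of the unhindered 1,1-disubstituted alkene turns the methallyl into the isobutyl group; no stereocentre is formed and the arene, silyl ether and tertiary alcohol are untouched.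

Step 13
Reactants: 19 (1R,4S,4aR,7S,8aS)-1,4a-dimethyl-4-[(1S)-3-methyl-1-(2,4,6-trimethoxyphenyl)butyl]-7-{2-[(triethylsilyl)oxy]propan-2-yl}decahydronaphthalen-1-ol
Product: 21 5-{(1S)-1-[(1S,4R,4aS,6S,8aR)-4-hydroxy-4,8a-dimethyl-6-{2-[(triethylsilyl)oxy]propan-2-yl}decahydronaphthalen-1-yl]-3-methylbutyl}-2,4,6-trimethoxybenzene-1,3-dicarbaldehyde, via monoformyl aminoalkoxide 20 (not isolated)
Conditions: s-BuLi, TMEDA, THF, −78 to −20 °C; DMF; then s-BuLi, −78 to −20 °C; DMF; aq. NH4Cl
Reagents that add atoms: N,N-dimethylformamide, CN(C)C=O
Why: Directed ortho-metalation and formylation run twice in one flask: each free ring position lies between two methoxy groups, and after the first DMF quench the aldehyde stays masked as its lithium α-amino alkoxide 20 during the second lithiation. The C4 hydroxyl is carried as its lithium alkoxide, and the basic medium avoids the dehydration that Lewis-acid formylation would cause.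

Step 14
Reactants: 21 5-{(1S)-1-[(1S,4R,4aS,6S,8aR)-4-hydroxy-4,8a-dimethyl-6-{2-[(triethylsilyl)oxy]propan-2-yl}decahydronaphthalen-1-yl]-3-methylbutyl}-2,4,6-trimethoxybenzene-1,3-dicarbaldehyde
Product: 23 2,4,6-trihydroxy-5-{(1S)-1-[(1S,4R,4aS,6S,8aR)-4-hydroxy-6-(2-hydroxypropan-2-yl)-4,8a-dimethyldecahydronaphthalen-1-yl]-3-methylbutyl}benzene-1,3-dicarbaldehyde (target), via TES-protected triphenol 22 (not isolated)
Conditions: 4-MeC6H4SNa (excess), HMPA–toluene, 110 °C; then 2 M aq. HCl, THF, rt
Reagents that add atoms: none
Why: Thiolate SN2 attack at the three methyl groups, each ortho or para to a formyl group so that a stabilised phenoxide leaves; the basic medium spares both tertiary alcohols. Acidification then protonates the phenoxides and dilute acid hydrolyses the tertiary silyl ether without dehydration.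

## Compound list

1 | (S)-(+)-carvone, (5S)-2-methyl-5-(prop-1-en-2-yl)cyclohex-2-en-1-one | CC1=CC[C@@H](CC1=O)C(C)=C | starting material
2 | (5S)-5-(2-hydroxypropan-2-yl)-2-methylcyclohex-2-en-1-one | CC1=CC[C@@H](CC1=O)C(C)(C)O | intermediate
3 | (5S)-2-methyl-5-{2-[(triethylsilyl)oxy]propan-2-yl}cyclohex-2-en-1-one | CC1=CC[C@@H](CC1=O)C(C)(C)O[Si](CC)(CC)CC | intermediate
4 | lithium (5S)-2-methyl-5-{2-[(triethylsilyl)oxy]propan-2-yl}cyclohex-1-en-1-olate | [Li]OC1=C(C)CC[C@H](C(C)(C)O[Si](CC)(CC)CC)C1 | intermediate (not isolated)
5 | (5S)-2-methyl-5-{2-[(triethylsilyl)oxy]propan-2-yl}cyclohex-1-en-1-yl trifluoromethanesulfonate | O=S(=O)(OC1=C(C)CC[C@H](C(C)(C)O[Si](CC)(CC)CC)C1)C(F)(F)F | intermediate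
6 | tributyl(1-ethoxyvinyl)stannane | CCCC[Sn](CCCC)(CCCC)C(=C)OCC | starting material
7 | triethyl({2-[(1S)-3-(1-ethoxyethenyl)-4-methylcyclohex-3-en-1-yl]propan-2-yl}oxy)silane (ring B 2-ethoxydiene) | C=C(OCC)C1=C(C)CC[C@H](C(C)(C)O[Si](CC)(CC)CC)C1 | intermediate
8 | 3-acryloyl-1,3-oxazolidin-2-one | C=CC(=O)N1CCOC1=O | starting material
9 | endo adduct, 3-{[(1R,6S,8aR)-4-ethoxy-8a-methyl-6-{2-[(triethylsilyl)oxy]propan-2-yl}-1,2,3,5,6,7,8,8a-octahydronaphthalen-1-yl]carbonyl}-1,3-oxazolidin-2-one | O=C(N1CCOC1=O)[C@@H]1CCC(OCC)=C2C[C@@H](C(C)(C)O[Si](CC)(CC)CC)CC[C@]12C | intermediate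
10 | [(1R,6S,8aR)-4-ethoxy-8a-methyl-6-{2-[(triethylsilyl)oxy]propan-2-yl}-1,2,3,5,6,7,8,8a-octahydronaphthalen-1-yl]methanol | OC[C@@H]1CCC(OCC)=C2C[C@@H](C(C)(C)O[Si](CC)(CC)CC)CC[C@]12C | intermediate
11 | (4R,4aR,7S,8aS)-4-(hydroxymethyl)-4a-methyl-7-{2-[(triethylsilyl)oxy]propan-2-yl}octahydronaphthalen-1(2H)-one | OC[C@@H]1CCC(=O)[C@H]2C[C@@H](C(C)(C)O[Si](CC)(CC)CC)CC[C@]12C | intermediate
12 | (1R,4R,4aR,7S,8aS)-4-(hydroxymethyl)-1,4a-dimethyl-7-{2-[(triethylsilyl)oxy]propan-2-yl}decahydronaphthalen-1-ol | OC[C@@H]1CC[C@@](C)(O)[C@H]2C[C@@H](C(C)(C)O[Si](CC)(CC)CC)CC[C@]12C | intermediate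
13 | (1R,4R,4aS,6S,8aS)-4-hydroxy-4,8a-dimethyl-6-{2-[(triethylsilyl)oxy]propan-2-yl}decahydronaphthalene-1-carbaldehyde | O=C[C@@H]1CC[C@@](C)(O)[C@H]2C[C@@H](C(C)(C)O[Si](CC)(CC)CC)CC[C@]12C | intermediate
14 | 1,3,5-trimethoxybenzene | COc1cc(OC)cc(OC)c1 | starting material
15 | 2,4,6-trimethoxyphenyllithium | [Li]c1c(OC)cc(OC)cc1OC | intermediate (not isolated)
16 | (1R,4R,4aR,7S,8aS)-4-[hydroxy(2,4,6-trimethoxyphenyl)methyl]-1,4a-dimethyl-7-{2-[(triethylsilyl)oxy]propan-2-yl}decahydronaphthalen-1-ol (both C9' epimers) | OC(c1c(OC)cc(OC)cc1OC)[C@@H]1CC[C@@](C)(O)[C@H]2C[C@@H](C(C)(C)O[Si](CC)(CC)CC)CC[C@]12C | intermediate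
17 | trimethyl(2-methylallyl)silane | C=C(C)C[Si](C)(C)C | starting material
18 | (1R,4S,4aR,7S,8aS)-1,4a-dimethyl-4-[(1S)-3-methyl-1-(2,4,6-trimethoxyphenyl)but-3-en-1-yl]-7-{2-[(triethylsilyl)oxy]propan-2-yl}decahydronaphthalen-1-ol | C=C(C)C[C@H](c1c(OC)cc(OC)cc1OC)[C@@H]1CC[C@@](C)(O)[C@H]2C[C@@H](C(C)(C)O[Si](CC)(CC)CC)CC[C@]12C | intermediate
19 | (1R,4S,4aR,7S,8aS)-1,4a-dimethyl-4-[(1S)-3-methyl-1-(2,4,6-trimethoxyphenyl)butyl]-7-{2-[(triethylsilyl)oxy]propan-2-yl}decahydronaphthalen-1-ol | CC(C)C[C@H](c1c(OC)cc(OC)cc1OC)[C@@H]1CC[C@@](C)(O)[C@H]2C[C@@H](C(C)(C)O[Si](CC)(CC)CC)CC[C@]12C | intermediate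
20 | dilithium salt of the monoformylated arene: lithium α-(dimethylamino)alkoxide at the new formyl carbon and lithium alkoxide at C4 | CC(C)C[C@H](c1c(OC)cc(OC)c(C(O[Li])N(C)C)c1OC)[C@@H]1CC[C@@](C)(O[Li])[C@H]2C[C@@H](C(C)(C)O[Si](CC)(CC)CC)CC[C@]12C | intermediate (not isolated)
21 | 5-{(1S)-1-[(1S,4R,4aS,6S,8aR)-4-hydroxy-4,8a-dimethyl-6-{2-[(triethylsilyl)oxy]propan-2-yl}decahydronaphthalen-1-yl]-3-methylbutyl}-2,4,6-trimethoxybenzene-1,3-dicarbaldehyde | CC(C)C[C@H](c1c(OC)c(C=O)c(OC)c(C=O)c1OC)[C@@H]1CC[C@@](C)(O)[C@H]2C[C@@H](C(C)(C)O[Si](CC)(CC)CC)CC[C@]12C | intermediate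
22 | C11 triethylsilyl ether of the target (2,4,6-trihydroxy analogue of 21) | CC(C)C[C@H](c1c(O)c(C=O)c(O)c(C=O)c1O)[C@@H]1CC[C@@](C)(O)[C@H]2C[C@@H](C(C)(C)O[Si](CC)(CC)CC)CC[C@]12C | intermediate (not isolated)
23 | 2,4,6-trihydroxy-5-{(1S)-1-[(1S,4R,4aS,6S,8aR)-4-hydroxy-6-(2-hydroxypropan-2-yl)-4,8a-dimethyldecahydronaphthalen-1-yl]-3-methylbutyl}benzene-1,3-dicarbaldehyde | CC(C)C[C@H](c1c(O)c(C=O)c(O)c(C=O)c1O)[C@@H]1CC[C@@](C)(O)[C@H]2C[C@@H](C(C)(C)O)CC[C@]12C | target

## Step count and least certain steps

Total: 14 steps. Longest linear sequence: 14 steps (1 to 23); 6, 8, 14 and 17 are purchased.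

Step 5 (key step). The most likely failures are insufficient facial selectivity, because the catalyst has to work against the torsional preference of ring B, and low reactivity or Lewis-acid-induced hydrolysis of the hindered diene, whose inside methyl disfavours the s-cis form. Fallback with a covalently bound controller: setting out from 7, cycloaddition with (4S)-3-acryloyl-4-benzyl-1,3-oxazolidin-2-one promoted by Et2AlCl (CH2Cl2, −78 °C), in which the benzyl group shields the Re face of the α-carbon of the chelated s-cis imide, should give the auxiliary-bound endo adduct F1; LiBH4 reduction of F1 comes back to the route at 10.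

Step 7. The most likely failure is poor facial selectivity of protonation at C5, because the axial C1 substituent hinders the face anti to C14, or later epimerisation to the cis-fused ketone, which is estimated to be of comparable stability. Fallback that sets C5 by delivery of hydrogen, not of a proton: setting out from 10, hydrolysis without regard to C5 gives a ketone mixture containing the cis-fused ketone F2; TMSCl, NaI and Et3N in MeCN convert the mixture into the bis-silylated C4=C5 enol ether F3; Saegusa–Ito oxidation with Pd(OAc)2 and mild cleavage of the primary silyl ether give the C5=C6 enone F4; hydroxyl-directed hydrogenation with [Ir(cod)(PCy3)(py)]PF6 under H2, in which the C9' hydroxyl on the face anti to C14 binds the metal and delivers hydrogen to C5 from that face, comes back to the route at 11.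

Step 11. The most likely failure is insufficient diastereoselectivity at C9' when the free cation is trapped, or loss of H1 from the cation to give a styrene. Fallback by stereospecific substitution: setting out from 16, the (9'S)-carbinol is separated (the Felkin–Anh epimer expected from step 10, whose hydroxyl occupies the position of the future CH2 group) and complexed with (η6-naphthalene)Cr(CO)3 (THF, 70 °C) to give the tricarbonylchromium carbinol complex F5; ionisation with BF3·OEt2 in the presence of 17 at −78 °C, with leaving group and nucleophile both anti to the metal and hence overall retention, gives the tricarbonylchromium methallyl complex F6; decomplexation with I2 comes back to the route at 18.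

Step 13. The most likely failure is incomplete second lithiation, giving the monoaldehyde, or attack of the base on the masked aldehyde. Fallback by halogen–metal exchange in place of deprotonation: setting out from 19, N-bromosuccinimide (2 equiv, MeCN, 0 °C) brominates both activated ring positions to give the dibromide F7; bromine–lithium exchange with t-BuLi at −78 °C followed by DMF, carried out twice in one flask, comes back to the route at 21.

Step 14. The most likely failure is incomplete cleavage of the third methyl ether, or degradation of the dialdehyde under hot basic conditions. Fallback that avoids O-methyl protection: setting out from 13, condensation with 2,4,6-trihydroxybenzene-1,3-dicarbaldehyde (A1 of Alternative 1) under mild amine/acid catalysis in the presence of 17 (Knoevenagel condensation and conjugate allylation in the flask) would give the silyl-protected methallyl triphenol F8; chemoselective hydrogenation of the 1,1-disubstituted alkene with RhCl(PPh3)3 under H2 comes back to the route at 22, which dilute acid converts to 23 as in step 14.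

## Further compounds

F1 | step 5 | (4S)-4-benzyl-3-{[(1R,6S,8aR)-4-ethoxy-8a-methyl-6-{2-[(triethylsilyl)oxy]propan-2-yl}-1,2,3,5,6,7,8,8a-octahydronaphthalen-1-yl]carbonyl}-1,3-oxazolidin-2-one | O=C(N1[C@@H](Cc2ccccc2)COC1=O)[C@@H]1CCC(OCC)=C2C[C@@H](C(C)(C)O[Si](CC)(CC)CC)CC[C@]12C
F2 | step 7 | cis-fused C5 epimer of 11 | OC[C@@H]1CCC(=O)[C@@H]2C[C@@H](C(C)(C)O[Si](CC)(CC)CC)CC[C@]12C
F3 | step 7 | C4=C5 trimethylsilyl enol ether of 11 with the C9' hydroxyl as trimethylsilyl ether | C[Si](C)(C)OC[C@@H]1CCC(O[Si](C)(C)C)=C2C[C@@H](C(C)(C)O[Si](CC)(CC)CC)CC[C@]12C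
F4 | step 7 | C5=C6 enone corresponding to 11 | OC[C@@H]1CCC(=O)C2=C[C@@H](C(C)(C)O[Si](CC)(CC)CC)CC[C@]12C
F5 | step 11 | tricarbonylchromium complex of the (9'S) epimer of 16 | O[C@H](c1c(OC)cc(OC)cc1OC)[C@@H]1CC[C@@](C)(O)[C@H]2C[C@@H](C(C)(C)O[Si](CC)(CC)CC)CC[C@]12C.[Cr].[C-]#[O+].[C-]#[O+].[C-]#[O+]
F6 | step 11 | tricarbonylchromium complex of 18 | C=C(C)C[C@H](c1c(OC)cc(OC)cc1OC)[C@@H]1CC[C@@](C)(O)[C@H]2C[C@@H](C(C)(C)O[Si](CC)(CC)CC)CC[C@]12C.[Cr].[C-]#[O+].[C-]#[O+].[C-]#[O+]
F7 | step 13 | 3',5'-dibromo derivative of 19 | CC(C)C[C@H](c1c(OC)c(Br)c(OC)c(Br)c1OC)[C@@H]1CC[C@@](C)(O)[C@H]2C[C@@H](C(C)(C)O[Si](CC)(CC)CC)CC[C@]12C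
F8 | step 14 | methallyl analogue of 22 (C11 triethylsilyl ether) | C=C(C)C[C@H](c1c(O)c(C=O)c(O)c(C=O)c1O)[C@@H]1CC[C@@](C)(O)[C@H]2C[C@@H](C(C)(C)O[Si](CC)(CC)CC)CC[C@]12C
A1 | alternative 1 | 2,4,6-trihydroxybenzene-1,3-dicarbaldehyde (2,4-diformylphloroglucinol) | O=Cc1c(O)cc(O)c(C=O)c1O
A2 | alternative 1 | (1R,4R,4aS,6S,8aS)-4-hydroxy-6-(2-hydroxypropan-2-yl)-4,8a-dimethyldecahydronaphthalene-1-carbaldehyde | O=C[C@@H]1CC[C@@](C)(O)[C@H]2C[C@@H](C(C)(C)O)CC[C@]12C
A3 | alternative 1 | o-quinone methide from A1 and A2 | O=CC1=C(O)C(C=O)=C(O)C(=C[C@@H]2CC[C@@](C)(O)[C@H]3C[C@@H](C(C)(C)O)CC[C@]23C)C1=O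
A4 | alternative 1 | methallyl analogue of the target | C=C(C)C[C@H](c1c(O)c(C=O)c(O)c(C=O)c1O)[C@@H]1CC[C@@](C)(O)[C@H]2C[C@@H](C(C)(C)O)CC[C@]12C
A5 | alternative 2 | (R)-linalool | CC(C)=CCC[C@@](C)(O)C=C
A6 | alternative 2 | (6R,7E)-2,6-dimethyl-9-methylidene-6,10-bis[(triethylsilyl)oxy]-10-methylundeca-1,7-dien-3-one (trienone) | C=C(C)C(=O)CC[C@@](C)(O[Si](CC)(CC)CC)/C=C/C(=C)C(C)(C)O[Si](CC)(CC)CC
A7 | alternative 2 | trans-fused octalone with C1 ketone and C6=C7 alkene | O=C1CC[C@@](C)(O[Si](CC)(CC)CC)[C@H]2C=C(C(C)(C)O[Si](CC)(CC)CC)CC[C@]12C
A8 | alternative 3 | 3-[2-(1-methyl-4-oxocyclohexa-2,5-dien-1-yl)-1,3-dioxolan-2-yl]propanal | O=CCCC1(OCCO1)C2(C)C=CC(=O)C=C2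
A9 | alternative 3 | bicyclic enedione, trans-fused form | O=C1CCC2(OCCO2)[C@@]3(C)C=CC(=O)C[C@H]13
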